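## Structural features

The target is built on a cyclohexane ring (C6–C11) whose C7 and C10 are tied together by an oxygen atom, giving a 7-oxabicyclo[2.2.1]heptane with C7 (methyl-bearing) and C10 (CH) as bridgeheads. Two arms leave the two-carbon bridge C6–C11: C6 carries the chain C5–C1 ending in the tertiary vinyl carbinol C3 (3S), and the quaternary C11 carries a methyl group and the chain C12–C15 ending in a secondary bromide (C14, S) next to a tertiary chloride (C15). The four ring stereocentres are contiguous (C10 S, C11 S, C6 S, C7 R): the C11 methyl and the C6 chain are exo, on the side of the oxygen bridge, and the C11 chain is endo, so the two chains on C6 and C11 are trans. C3 and C14 lie four and three bonds from the nearest ring stereocentre and cannot be set by relay from the ring. The fragile groups are the tertiary allylic alcohol (ionisation and allylic transposition in acid), the vicinal bromochloride (elimination with base, reductive elimination with zinc or hydride) and the tertiary C7–O ether bond (reversible in strong acid). The real difficulty is the crowded C10–C11–C6–C7 array, with a quaternary carbon wedged between the oxygenated bridgehead and the chain-bearing C6, together with the remote C14. The feature used here is the 1,4 relation across the ring between the C10 oxygen and the methyl-bearing C7: a cyclohex-3-enol with its olefin at C6=C7 is one Markovnikov addition away from the bicycle, and its C7 methyl, C10 stereocentre and C11 methylene are already present in the cyclohexenone ring of carvone.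

## Logic of the disconnections

27 ⇒ 26. Cut: C14–Br and C15–Cl. Reason: the vicinal bromochloride tolerates neither the zinc of step 17, the hydride of step 14, nor the basic ylide and phosphonate of steps 12 and 13, so it is made last from the C14=C15 olefin; Markovnikov opening of a bromiranium ion puts bromine on the secondary and chlorine on the tertiary carbon. Gain: two halogens and one stereocentre are exchanged for a prenyl terminus. Demand: C14 is three bonds from C11, so its configuration must come from the reagent, which must also prefer the trisubstituted olefin to the C1=C2 vinyl group.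

26 ⇒ 25 ⇒ 24 ⇒ 23. Cut: the C3–OH/C1=C2 unit is read as a transposed 2,3-epoxy alcohol, so the bonds concerned are the epoxide C2–O bond and the C1–I bond. Reason: C3 is four bonds from C6, and an unselective vinyl addition to a methyl ketone would give both epimers; an allylic alcohol lets a tartrate-controlled epoxidation set C3. Gain: the quaternary carbinol is reduced to the geometry of a trisubstituted olefin. Demand: 23 must be the pure E isomer, and the reductive opening must leave C14=C15 alone.

23 ⇒ 22 ⇒ 21. Cut: C2=C3, after adjusting the oxidation level at C1. Reason: this leaves at C3 a methyl ketone, the one chain terminus that is indifferent to the strong acid of the key step. Gain: two carbons are removed. Demand: E selectivity, or clean removal of the Z ester.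

21 ⇒ 20 ⇒ 19 ⇒ 18. Cut: C14=C15, then the C14 aldehyde back to a benzyl-protected alcohol. Reason: a trisubstituted olefin in the C11 arm would itself be protonated in step 9, and a free primary hydroxyl there could trap a C6 cation as a six-membered ether, so the arm crosses that step as a three-carbon benzyl ether. Gain: the arm shrinks to a spectator chain. Demand: the benzyl group must be removed while the molecule holds no olefin, and the ylide must take the aldehyde in preference to the ketone.

18 ⇒ 17. Cut: C7–O. Reason: it is the one ring bond whose formation also creates both remaining ring stereocentres (C6, C7) under the control of the two that exist (C10, C11). Gain: one ring and two stereocentres; what remains is a monocyclic cyclohexenol. Demand: capture at C7 by the C10 hydroxyl, with hydrogen delivered to C6 from the opposite face, in the presence of a ketone and a benzyl ether.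

17 ⇒ 15 (through 16). Cut: no skeletal bond; the C10 acetate and the dioxolane are removed. Reason: the C10 oxygen stays acylated until C6 is no longer a carbonyl carbon, because a free β-hydroxy ketone with a quaternary α-carbon invites retro-aldol cleavage of C10–C11. The ketone stays masked through the organozinc step and is unmasked before step 9, so that no oxocarbenium ion can form beside the olefin under anhydrous acid. Gain: 15 is inert to the coupling conditions. Demand: methanolysis of a hindered secondary acetate.

15 ⇒ 12 + 13 (through 14). Cut: C5–C6. Reason: cross-coupling at an enol triflate places the olefin exactly at C6=C7 and joins the ketone arm convergently. Gain: the four-carbon arm leaves as a commercial bromide. Demand: oxidative addition and transmetallation at a tetrasubstituted triflate flanked by a quaternary carbon.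

12 ⇒ 10 (through 11). Cut: C6–OTf back to the C6 carbonyl and C8–H back to the enone. Reason: 1,4-reduction of the enone gives a single enolate regioisomer, the one required. Demand: conjugate rather than carbonyl attack, and trapping before the enolate can attack the neighbouring acetate.

10 ⇒ 7 (through 8 and 9). Cut: C10–O back to the C10–isopropenyl bond. Reason: the group that steered the alkylation is exchanged for oxygen with retention by ozonolysis and Criegee rearrangement. Gain: C10 comes from the chiral pool. Demand: ozone must take the isopropenyl group and spare the enone olefin and the benzyl ether, which is why the allyl group is converted first.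

7 ⇒ 6 ⇒ 4. Cut: O–benzyl, then C14–O back to a terminal olefin. Reason: an allyl group is the best electrophile for the quaternisation and is a latent 3-oxypropyl chain. Demand: hydroboration of the allyl olefin in the presence of the isopropenyl group and the enone.

4 ⇒ 2 + 3 and 2 ⇒ 1. Cut: C11–C12 and C11–CH3. Reason: two successive α'-alkylations build the quaternary centre, methyl first and allyl second, so that the chain enters anti to the isopropenyl group and the methyl ends cis to the future C10 oxygen, as the exo methyl of the bicycle requires. Gain: everything traces to 1 and 3. Demand: kinetic α' enolisation and high facial selectivity in the second alkylation.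

## Other disconnections considered

Alternative 1: The cut runs through C5–C6 and C11–CH3 of a cyclohexenone in which C7 already carries its methyl group and its oxygen. The substrate would be the achiral quinol ether 4-(methoxymethoxy)-4-methylcyclohexa-2,5-dien-1-one A2.
- Forward key step: Cu(OTf)2 with a chiral binaphthol phosphoramidite would add bis[2-(2-methyl-1,3-dioxolan-2-yl)ethyl]zinc A3 to one of the two enantiotopic β-carbons (C6). The zinc enolate would then be methylated at C11 to give (4R,5S,6S)-4-(methoxymethoxy)-4,6-dimethyl-5-[2-(2-methyl-1,3-dioxolan-2-yl)ethyl]cyclohex-2-en-1-one A1. No ring closes.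
- In its favour: the absolute configuration would come from a catalyst acting on an achiral substrate, so either enantiomer is open. C6 would be set directly and independently of any later ring closure. The ketone arm, the C7 oxygen and the C11 methyl would all be present after one operation.
- Against it here: the oxygen bridge is still open and C10 is a ketone. The bridge would have to be closed later either by displacement at a secondary carbon next to a quaternary one, or by ionisation at C7, which discards the C7 stereocentre that the desymmetrisation created. C11 still needs its chain through alkylation of a hindered α-methyl ketone enolate, and half of the functionalised alkyl groups of A3 are wasted.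
- Comparison: on structure, A1 has C6 fixed before the bridge exists, whereas the chosen plan makes C6 and C7 together in step 9. In the control of C6 and in the free choice of enantiomer the alternative is the better plan. On mechanism, both use well-understood steps, but the chosen key step closes a ring and sets two stereocentres where the alternative's closes none. On step economy the two should be about equal up to the bicycle, since the alternative must still add the C11 chain, reduce C8=C9 and C10=O and close the bridge; both then face the same work at C3 and C14.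

Alternative 2: The cut is made at C7–O and C10–C11 together. The precursor would be the lactone-fused donor–acceptor cyclopropane methyl (1R,5R,6S)-6-methyl-2-oxo-6-(3-oxopropyl)-3-oxabicyclo[3.1.0]hexane-1-carboxylate A5, which derives from a Z trisubstituted allylic alcohol by intramolecular cyclopropanation and oxidative cleavage of the remote olefin.
- Forward key step: Sc(OTf)3 would open the cyclopropane at C7–C11. The tethered C10 aldehyde would add across it, oxygen to C7 with inversion and the malonate carbon C11 to C10, closing both rings of the bicycle. The product would be the tricyclic lactone ester methyl (1S,2R,6R,7R)-7-methyl-3-oxo-4,10-dioxatricyclo[5.2.1.0^2,6]decane-2-carboxylate A4.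
- In its favour: two rings and two bonds would form in one step. C7, C10 and C11 would be set at once, with C6 carried in from the cyclopropanation. The lactone locks the C6/C11 relationship, and the core would be reached in very few operations from an acyclic olefin of defined geometry.
- Against it here: C11 would carry two carboxyl-level carbons, one of which has to be taken down to the methyl group and the other extended to the C12–C15 arm. C5 would arrive as a lactone CH2–O that must be homologated to the C4–C1 arm, so many redox and deoxygenation steps at a neopentyl centre follow. The bridging mode, with the aldehyde tethered to the donor carbon, asks for a strained transition state. Enantiocontrol would rest on cyclopropanation of a trisubstituted allylic diazomalonate.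
- Comparison: on structure and ring-forming power the alternative is the better plan, with two rings against one. On mechanism, the chosen step has the simpler stereochemical argument (anti addition and thermodynamic convergence), while the alternative is stereospecific but depends on a demanding intramolecular geometry. On step economy the chosen plan should win, because its C11 substituents arrive at the right oxidation level and C10 comes from the chiral pool.

Alternative 3: The cut is made at C7–O and C6–C7. The precursor would be the keto alcohol (5S,6S,7E)-5-hydroxy-6-methyl-6-(4-methylpent-3-en-1-yl)-9-(trimethylsilyl)non-7-en-2-one A7, whose C10–C11 bond and quaternary centre would come from addition of a γ,γ-disubstituted Z allylboron reagent to an aldehyde, followed by cross-metathesis to the E allylsilane.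
- Forward key step: Me3SiOTf would turn the C10 hydroxyl and the C7 ketone into the five-membered cyclic oxocarbenium ion. The allylsilane would attack it through C6, closing both rings and leaving a vinyl group on C6. The product would be (1R,2S,3S,4S)-2-ethenyl-1,3-dimethyl-3-(4-methylpent-3-en-1-yl)-7-oxabicyclo[2.2.1]heptane A6.
- In its favour: this is the shortest way to the bicycle. Two rings, two bonds and the C6 and C7 stereocentres would come from one step, and the C11 arm with its C14=C15 olefin would already be complete, so no debenzylation, oxidation or Wittig step would be needed. The vinyl group is a clean handle for the C6 arm.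
- Against it here: C6 selectivity (vinyl exo or endo) would depend on the transition-state geometry of a bridging cyclisation and cannot be corrected by equilibration. The prenyl olefin must survive a strong silyl Lewis acid beside an oxocarbenium ion. The quaternary C11 next to the carbinol must come from a reagent-controlled allylboration. The C6 arm must still be grown from the vinyl group to the C3 carbinol.
- Comparison: in step economy up to the bicycle, and in having the C11 arm finished early, the alternative is the better plan. On structure the two are equal in what they must still do at C3 and C14. On mechanism the chosen plan is the safer, because C10 and C11 come from a chiral-pool ketone by alkylations of known facial sense, and C6 is backed by both anti addition and thermodynamic preference.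

Key step: step 9

Assumption on the chemistry: 2 is carried forward as its mixture of C6 epimers, because this centre becomes planar again in step 2; the catalyst pseudoenantiomer in step 18 is fixed by trial.

## Steps

Step 1
Reactants: 1 (S)-carvone, (5S)-2-methyl-5-(prop-1-en-2-yl)cyclohex-2-en-1-one
Product: 2 (5S)-2,6-dimethyl-5-(prop-1-en-2-yl)cyclohex-2-en-1-one (C6 epimer mixture, the 6R trans isomer expected to predominate)
Conditions: LiN(i-Pr)2, THF, −78 °C; MeI, −78 to 0 °C
Reagents that add atoms: iodomethane, CI
Why: Kinetic deprotonation of the enone at the α' methylene (the future C11) and SN2 methylation of the lithium enolate (enolate alkylation); the new centre need not be controlled because it is re-enolised in step 2.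

Step 2
Reactants: 2 (5S)-2,6-dimethyl-5-(prop-1-en-2-yl)cyclohex-2-en-1-one; 3 allyl bromide (3-bromoprop-1-ene)
Product: 4 (5R,6R)-2,6-dimethyl-6-(prop-2-en-1-yl)-5-(prop-1-en-2-yl)cyclohex-2-en-1-one
Conditions: LiN(i-Pr)2, THF, −78 to −20 °C; allyl bromide (3), DMPU, −78 °C to rt
Reagents that add atoms: none
Why: Enolate alkylation: the tetrasubstituted lithium enolate is allylated on the face anti to the neighbouring isopropenyl group, so the allyl group (future C12–C14) ends trans to isopropenyl and the methyl cis, which fixes quaternary C11; the change of the C5 descriptor from S to R reflects CIP priorities only.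

Step 3
Reactants: 4 (5R,6R)-2,6-dimethyl-6-(prop-2-en-1-yl)-5-(prop-1-en-2-yl)cyclohex-2-en-1-one
Product: 6 (5R,6R)-6-(3-hydroxypropyl)-2,6-dimethyl-5-(prop-1-en-2-yl)cyclohex-2-en-1-one, via alkyl(disiamyl)borane 5 (not isolated)
Conditions: Sia2BH (from BH3·THF and 2-methylbut-2-ene), THF, −10 to 0 °C; then NaBO3·4H2O, THF–H2O, rt
Reagents that add atoms: disiamylborane, CC(C)C(C)BC(C)C(C)C (boron residue present in 5 only); sodium perborate, [Na+].[Na+].O[B-]1(O)OO[B-](O)(O)OO1 (hydroxyl oxygen of 6)
Why: Anti-Markovnikov hydroboration–oxidation; the bulky dialkylborane should add to the monosubstituted allyl olefin much faster than to the 1,1-disubstituted isopropenyl group, the enone olefin or the hindered conjugated carbonyl, and perborate oxidises the C–B bond without the strongly basic peroxide that would epoxidise the enone.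

Step 4
Reactants: 6 (5R,6R)-6-(3-hydroxypropyl)-2,6-dimethyl-5-(prop-1-en-2-yl)cyclohex-2-en-1-one
Product: 7 (5R,6R)-6-[3-(benzyloxy)propyl]-2,6-dimethyl-5-(prop-1-en-2-yl)cyclohex-2-en-1-one
Conditions: 2-benzyloxy-1-methylpyridinium triflate, MgO, PhCF3, 85 °C
Reagents that add atoms: 2-benzyloxy-1-methylpyridinium trifluoromethanesulfonate, C[n+]1ccccc1OCc1ccccc1.[O-]S(=O)(=O)C(F)(F)F
Why: O-Benzylation of the primary alcohol by benzyl transfer from the pyridinium salt under buffered, essentially neutral conditions; no base is present that could form the dienolate of the enone and no strong acid that could touch the isopropenyl group.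

Step 5
Reactants: 7 (5R,6R)-6-[3-(benzyloxy)propyl]-2,6-dimethyl-5-(prop-1-en-2-yl)cyclohex-2-en-1-one
Product: 10 (1S,2R)-2-[3-(benzyloxy)propyl]-2,4-dimethyl-3-oxocyclohex-4-en-1-yl acetate, via methoxy hydroperoxide 8 (not isolated), via peroxyacetate 9 (not isolated)
Conditions: O3, CH2Cl2–MeOH, −78 °C (Sudan red end point); then Ac2O, Et3N, DMAP (cat.), 0 °C to rt
Reagents that add atoms: ozone, [O-][O+]=O (ring-bound ester oxygen); methanol, CO (methoxy group of 8 and 9, carbonyl oxygen of 10); acetic anhydride, CC(=O)OC(C)=O (acetyl group of 9 only)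
Why: Ozonolysis of the electron-rich isopropenyl group in methanol (the electron-poor enone olefin should react far more slowly) gives the α-methoxy hydroperoxide, whose peracetate undergoes Criegee rearrangement; the ring carbon migrates from carbon to oxygen with retention, so C10–O replaces C10–C with unchanged configuration, and the acetyl group of 10 is the former isopropenyl C–CH3 unit.

Step 6
Reactants: 10 (1S,2R)-2-[3-(benzyloxy)propyl]-2,4-dimethyl-3-oxocyclohex-4-en-1-yl acetate
Product: 12 (5S,6R)-5-acetoxy-6-[3-(benzyloxy)propyl]-2,6-dimethylcyclohex-1-en-1-yl trifluoromethanesulfonate, via lithium enolate 11 (not isolated)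
Conditions: LiBH(s-Bu)3, THF, −78 °C; then N-(5-chloropyridin-2-yl)bis(trifluoromethanesulfonyl)imide, −78 to 0 °C
Reagents that add atoms: N-(5-chloropyridin-2-yl)-1,1,1-trifluoro-N-(trifluoromethylsulfonyl)methanesulfonamide, O=S(=O)(N(c1ccc(Cl)cn1)S(=O)(=O)C(F)(F)F)C(F)(F)F; lithium tri-sec-butylborohydride, [Li+].CCC(C)[BH-](C(C)CC)C(C)CC (lithium of 11 only)
Why: Conjugate hydride reduction of the β-unsubstituted enone, whose carbonyl is shielded by the adjacent quaternary carbon, gives regiospecifically the C6=C7 enolate, which is O-sulfonylated in the same flask (enol triflate formation); trapping at −78 °C with the reactive pyridyl triflimide is meant to outrun acetyl transfer from the C10 acetate to the enolate oxygen.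

Step 7
Reactants: 12 (5S,6R)-5-acetoxy-6-[3-(benzyloxy)propyl]-2,6-dimethylcyclohex-1-en-1-yl trifluoromethanesulfonate; 13 2-(2-bromoethyl)-2-methyl-1,3-dioxolane
Product: 15 (1S,2S)-2-[3-(benzyloxy)propyl]-2,4-dimethyl-3-[2-(2-methyl-1,3-dioxolan-2-yl)ethyl]cyclohex-3-en-1-yl acetate, via alkylzinc bromide 14 (not isolated)
Conditions: 13, Zn dust (activated by BrCH2CH2Br and Me3SiCl), LiCl, THF, 40 °C; then 12, Pd(OAc)2 (cat.), SPhos (cat.), THF, 50 °C
Reagents that add atoms: zinc, [Zn] (zinc of 14 only)
Why: Negishi sp2–sp3 cross-coupling: zerovalent palladium formed in the flask inserts into the C–OTf bond, the primary alkylzinc transmetallates and reductive elimination forms C5–C6; a bulky electron-rich biarylphosphine is chosen because the triflate carbon is flanked by a quaternary carbon (2,6,6-trisubstituted cyclohexenyl triflates are established coupling partners), and acetate, ketal and benzyl ether are inert to the organozinc.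

Step 8
Reactants: 15 (1S,2S)-2-[3-(benzyloxy)propyl]-2,4-dimethyl-3-[2-(2-methyl-1,3-dioxolan-2-yl)ethyl]cyclohex-3-en-1-yl acetate
Product: 17 4-[(5S,6S)-6-[3-(benzyloxy)propyl]-5-hydroxy-2,6-dimethylcyclohex-1-en-1-yl]butan-2-one, via hydroxy ketal 16 (not isolated)
Conditions: K2CO3 (cat.), MeOH, rt; then aq. HCl (to pH 1), rt
Reagents that add atoms: water, O
Why: Base-catalysed transesterification removes the C10 acetate (safe now that C6 is no longer a carbonyl, so no retro-aldol cleavage of C10–C11 is possible), and dilute aqueous acid then hydrolyses the dioxolane to the methyl ketone; this acid is too weak and too wet to protonate the tetrasubstituted olefin at a useful rate.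

Step 9
Reactants: 17 4-[(5S,6S)-6-[3-(benzyloxy)propyl]-5-hydroxy-2,6-dimethylcyclohex-1-en-1-yl]butan-2-one
Product: 18 4-[(1R,2S,3S,4S)-3-[3-(benzyloxy)propyl]-1,3-dimethyl-7-oxabicyclo[2.2.1]heptan-2-yl]butan-2-one
Conditions: TfOH (5–10 mol %), CH2Cl2, −20 to 0 °C
Reagents that add atoms: none
Why: The acid protonates C6 of the tetrasubstituted olefin and the C10 hydroxyl, held 1,4-cis across the ring, attacks C7 as positive charge develops there (concerted with proton transfer or just after it), after which the oxonium ion returns the proton to the catalyst. The closest known reaction type is the acid-catalysed transannular Markovnikov hydroalkoxylation of 4-hydroxy-1-methylcyclohexenes to 1,4-epoxy-p-menthane (1,4-cineole-type) ethers. One ring closes: counted through the C8–C9 tether the oxolane O–C7–C8–C9–C10 forms in the 5-exo-trig mode (C6 stays outside it), and the same C7–O bond completes the second five-membered ring O–C7–C6–C11–C10 of the bicycle. C7 is controlled by C10, because the oxygen can bridge only on its own face, which places the C7 methyl at the bridgehead with the R configuration. C6 is controlled by anti addition: the proton arrives on the face opposite the incoming oxygen, leaving H endo and the ketone chain exo, cis to the C11 methyl and trans to the C11 chain. That epimer should also be the thermodynamic one, and since ether formation, deprotonation to the C5=C6, C7=C8 and exocyclic C7 olefin isomers and their reprotonation are all reversible under the catalyst, kinetic leaks are expected to drain back to 18. The step needs site selectivity (capture at C7 by the alcohol and not by the ketone oxygen, nor by the benzyl ether oxygen at an isomeric C6 cation) and freedom from 1,2-shifts out of quaternary C11. The cis 1,4 geometry fixed in steps 2 and 5, the five-membered intramolecular transition state, the low temperature and the catalytic amount of a non-nucleophilic acid are what should secure this.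

Step 10
Reactants: 18 4-[(1R,2S,3S,4S)-3-[3-(benzyloxy)propyl]-1,3-dimethyl-7-oxabicyclo[2.2.1]heptan-2-yl]butan-2-one
Product: 19 4-[(1R,2S,3S,4S)-3-(3-hydroxypropyl)-1,3-dimethyl-7-oxabicyclo[2.2.1]heptan-2-yl]butan-2-one
Conditions: H2 (1 atm), 10% Pd/C, EtOAc, rt
Reagents that add atoms: none
Why: Hydrogenolysis of the benzyl ether at the one stage of the route that holds no olefin; the dialkyl ketone and the non-benzylic bridging ether are not affected.

Step 11
Reactants: 19 4-[(1R,2S,3S,4S)-3-(3-hydroxypropyl)-1,3-dimethyl-7-oxabicyclo[2.2.1]heptan-2-yl]butan-2-one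
Product: 20 4-[(1R,2S,3S,4S)-1,3-dimethyl-3-(3-oxopropyl)-7-oxabicyclo[2.2.1]heptan-2-yl]butan-2-one
Conditions: PhI(OAc)2, TEMPO (cat.), CH2Cl2, rt
Reagents that add atoms: none
Why: Nitroxyl (oxoammonium) catalysed oxidation of the primary alcohol, which stops at the aldehyde and leaves the ketone untouched.

Step 12
Reactants: 20 4-[(1R,2S,3S,4S)-1,3-dimethyl-3-(3-oxopropyl)-7-oxabicyclo[2.2.1]heptan-2-yl]butan-2-one
Product: 21 4-[(1R,2S,3S,4S)-1,3-dimethyl-3-(4-methylpent-3-en-1-yl)-7-oxabicyclo[2.2.1]heptan-2-yl]butan-2-one
Conditions: i-PrPPh3 iodide, n-BuLi, THF, 0 °C; then 20 (ylide about 1.1 equiv), −78 to 0 °C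
Reagents that add atoms: isopropyltriphenylphosphonium iodide, CC(C)[P+](c1ccccc1)(c1ccccc1)c1ccccc1.[I-]
Why: Wittig olefination forms C14=C15; the hindered non-stabilised ylide, used in slight excess at low temperature, should react with the aldehyde much faster than with the methyl ketone, and no olefin geometry arises because C15 carries two methyl groups.

Step 13
Reactants: 21 4-[(1R,2S,3S,4S)-1,3-dimethyl-3-(4-methylpent-3-en-1-yl)-7-oxabicyclo[2.2.1]heptan-2-yl]butan-2-one
Product: 22 ethyl (2E)-5-[(1R,2S,3S,4S)-1,3-dimethyl-3-(4-methylpent-3-en-1-yl)-7-oxabicyclo[2.2.1]heptan-2-yl]-3-methylpent-2-enoate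
Conditions: (EtO)2P(O)CH2CO2Et, NaH, THF, 0 °C to reflux; chromatographic removal of the Z ester
Reagents that add atoms: triethyl phosphonoacetate, CCOC(=O)CP(=O)(OCC)OCC
Why: Horner–Wadsworth–Emmons olefination of the methyl ketone, which should favour the E trisubstituted ester (larger chain trans to the ester); the minor Z isomer has to be removed here because it would lead to the C3 epimer.

Step 14
Reactants: 22 ethyl (2E)-5-[(1R,2S,3S,4S)-1,3-dimethyl-3-(4-methylpent-3-en-1-yl)-7-oxabicyclo[2.2.1]heptan-2-yl]-3-methylpent-2-enoate
Product: 23 (2E)-5-[(1R,2S,3S,4S)-1,3-dimethyl-3-(4-methylpent-3-en-1-yl)-7-oxabicyclo[2.2.1]heptan-2-yl]-3-methylpent-2-en-1-ol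
Conditions: i-Bu2AlH, CH2Cl2, −78 °C
Reagents that add atoms: none
Why: 1,2-Reduction of the conjugated ester to the allylic alcohol by the aluminium hydride; olefins and the ether are inert.

Step 15
Reactants: 23 (2E)-5-[(1R,2S,3S,4S)-1,3-dimethyl-3-(4-methylpent-3-en-1-yl)-7-oxabicyclo[2.2.1]heptan-2-yl]-3-methylpent-2-en-1-ol
Product: 24 [(2S,3S)-3-{2-[(1R,2S,3S,4S)-1,3-dimethyl-3-(4-methylpent-3-en-1-yl)-7-oxabicyclo[2.2.1]heptan-2-yl]ethyl}-3-methyloxiran-2-yl]methanol
Conditions: Ti(OiPr)4 (cat.), L-(+)-diethyl tartrate (cat.), t-BuOOH, 4 Å molecular sieves, CH2Cl2, −20 °C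
Reagents that add atoms: tert-butyl hydroperoxide, CC(C)(C)OO
Why: Sharpless asymmetric epoxidation: the titanium tartrate complex binds the allylic alcohol and delivers oxygen to one face of C2=C3 only, L-(+)-tartrate giving the (2S,3S) epoxide of an E 3,3-disubstituted allylic alcohol; this sets C3 by reagent control, and the isolated C14=C15 olefin, which has no directing hydroxyl, is not epoxidised.

Step 16
Reactants: 24 [(2S,3S)-3-{2-[(1R,2S,3S,4S)-1,3-dimethyl-3-(4-methylpent-3-en-1-yl)-7-oxabicyclo[2.2.1]heptan-2-yl]ethyl}-3-methyloxiran-2-yl]methanol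
Product: 25 (2R,3S)-3-{2-[(1R,2S,3S,4S)-1,3-dimethyl-3-(4-methylpent-3-en-1-yl)-7-oxabicyclo[2.2.1]heptan-2-yl]ethyl}-2-(iodomethyl)-3-methyloxirane
Conditions: I2, PPh3, imidazole, Et2O–MeCN, 0 °C
Reagents that add atoms: iodine, II
Why: Appel-type conversion of the primary alcohol into the iodide through the alkoxyphosphonium salt; no stereocentre is touched (the change of the C2 descriptor reflects CIP priorities only).

Step 17
Reactants: 25 (2R,3S)-3-{2-[(1R,2S,3S,4S)-1,3-dimethyl-3-(4-methylpent-3-en-1-yl)-7-oxabicyclo[2.2.1]heptan-2-yl]ethyl}-2-(iodomethyl)-3-methyloxirane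
Product: 26 (3S)-5-[(1R,2S,3S,4S)-1,3-dimethyl-3-(4-methylpent-3-en-1-yl)-7-oxabicyclo[2.2.1]heptan-2-yl]-3-methylpent-1-en-3-ol
Conditions: Zn dust, AcOH, MeOH, rt
Reagents that add atoms: none
Why: Reductive ring opening of the 2,3-epoxy iodide: zinc inserts into the C–I bond and β-elimination breaks the C2–O bond, giving the C1=C2 vinyl group and leaving the C3–O bond, and hence the 3S configuration from step 15, untouched.

Step 18
Reactants: 26 (3S)-5-[(1R,2S,3S,4S)-1,3-dimethyl-3-(4-methylpent-3-en-1-yl)-7-oxabicyclo[2.2.1]heptan-2-yl]-3-methylpent-1-en-3-ol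
Product: 27 (3S)-5-[(1R,2S,3S,4S)-3-[(3S)-3-bromo-4-chloro-4-methylpentyl]-1,3-dimethyl-7-oxabicyclo[2.2.1]heptan-2-yl]-3-methylpent-1-en-3-ol
Conditions: NBS, Et3SiCl, (DHQD)2PHAL or (DHQ)2PHAL (20 mol %), CH2Cl2–hexane, −60 °C
Reagents that add atoms: N-bromosuccinimide, O=C1CCC(=O)N1Br; chlorotriethylsilane, CC[Si](Cl)(CC)CC
Why: Proposed new method: the quinuclidine nitrogen of the cinchona alkaloid dimer takes up Br+ from NBS and passes it to one face of the electron-rich C14=C15 olefin inside its chiral pocket, and chloride released from Et3SiCl opens the bromiranium ion at the tertiary C15 (Markovnikov, anti), which puts bromine on C14 and chlorine on C15 and leaves the less nucleophilic C1=C2 vinyl group alone; the closest known reaction types are the cinchona-dimer-catalysed enantioselective vicinal dihalogenation of aryl- or amide-substituted olefins with an N-halo imide and a silyl chloride, and the unselective Markovnikov bromochlorination of trisubstituted olefins, whereas facial control on a purely aliphatic trisubstituted olefin without a directing group has not been shown.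

## Compound list

1 | (S)-carvone, (5S)-2-methyl-5-(prop-1-en-2-yl)cyclohex-2-en-1-one | CC1=CC[C@@H](CC1=O)C(C)=C | starting material
2 | (5S)-2,6-dimethyl-5-(prop-1-en-2-yl)cyclohex-2-en-1-one (C6 epimer mixture) | O=C1C(C)=CC[C@H](C(C)=C)C1C | intermediate
3 | allyl bromide | C=CCBr | starting material
4 | (5R,6R)-2,6-dimethyl-6-(prop-2-en-1-yl)-5-(prop-1-en-2-yl)cyclohex-2-en-1-one | O=C1C(C)=CC[C@H](C(C)=C)[C@@]1(C)CC=C | intermediate
5 | (5R,6R)-6-{3-[bis(3-methylbutan-2-yl)boranyl]propyl}-2,6-dimethyl-5-(prop-1-en-2-yl)cyclohex-2-en-1-one | O=C1C(C)=CC[C@H](C(C)=C)[C@@]1(C)CCCB(C(C)C(C)C)C(C)C(C)C | intermediate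
6 | (5R,6R)-6-(3-hydroxypropyl)-2,6-dimethyl-5-(prop-1-en-2-yl)cyclohex-2-en-1-one | O=C1C(C)=CC[C@H](C(C)=C)[C@@]1(C)CCCO | intermediate
7 | (5R,6R)-6-[3-(benzyloxy)propyl]-2,6-dimethyl-5-(prop-1-en-2-yl)cyclohex-2-en-1-one | O=C1C(C)=CC[C@H](C(C)=C)[C@@]1(C)CCCOCc1ccccc1 | intermediate
8 | (5S,6R)-6-[3-(benzyloxy)propyl]-5-(1-hydroperoxy-1-methoxyethyl)-2,6-dimethylcyclohex-2-en-1-one (both configurations at the peroxy carbon) | O=C1C(C)=CC[C@H](C(C)(OC)OO)[C@@]1(C)CCCOCc1ccccc1 | intermediate
9 | (5S,6R)-5-[1-(acetylperoxy)-1-methoxyethyl]-6-[3-(benzyloxy)propyl]-2,6-dimethylcyclohex-2-en-1-one | O=C1C(C)=CC[C@H](C(C)(OC)OOC(C)=O)[C@@]1(C)CCCOCc1ccccc1 | intermediate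
10 | (1S,2R)-2-[3-(benzyloxy)propyl]-2,4-dimethyl-3-oxocyclohex-4-en-1-yl acetate | O=C1C(C)=CC[C@H](OC(C)=O)[C@@]1(C)CCCOCc1ccccc1 | intermediate
11 | lithium (5S,6R)-5-acetoxy-6-[3-(benzyloxy)propyl]-2,6-dimethylcyclohex-1-en-1-olate | [Li]OC1=C(C)CC[C@H](OC(C)=O)[C@@]1(C)CCCOCc1ccccc1 | intermediate
12 | (5S,6R)-5-acetoxy-6-[3-(benzyloxy)propyl]-2,6-dimethylcyclohex-1-en-1-yl trifluoromethanesulfonate | O=S(=O)(OC1=C(C)CC[C@H](OC(C)=O)[C@@]1(C)CCCOCc1ccccc1)C(F)(F)F | intermediate
13 | 2-(2-bromoethyl)-2-methyl-1,3-dioxolane | CC1(CCBr)OCCO1 | starting material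
14 | bromo[2-(2-methyl-1,3-dioxolan-2-yl)ethyl]zinc | CC1(CC[Zn]Br)OCCO1 | intermediate
15 | (1S,2S)-2-[3-(benzyloxy)propyl]-2,4-dimethyl-3-[2-(2-methyl-1,3-dioxolan-2-yl)ethyl]cyclohex-3-en-1-yl acetate | CC1(CCC2=C(C)CC[C@H](OC(C)=O)[C@@]2(C)CCCOCc2ccccc2)OCCO1 | intermediate
16 | (1S,2S)-2-[3-(benzyloxy)propyl]-2,4-dimethyl-3-[2-(2-methyl-1,3-dioxolan-2-yl)ethyl]cyclohex-3-en-1-ol | CC1(CCC2=C(C)CC[C@H](O)[C@@]2(C)CCCOCc2ccccc2)OCCO1 | intermediate
17 | 4-[(5S,6S)-6-[3-(benzyloxy)propyl]-5-hydroxy-2,6-dimethylcyclohex-1-en-1-yl]butan-2-one | CC(=O)CCC1=C(C)CC[C@H](O)[C@@]1(C)CCCOCc1ccccc1 | intermediate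
18 | 4-[(1R,2S,3S,4S)-3-[3-(benzyloxy)propyl]-1,3-dimethyl-7-oxabicyclo[2.2.1]heptan-2-yl]butan-2-one | CC(=O)CC[C@H]1[C@](C)(CCCOCc3ccccc3)[C@@H]2CC[C@@]1(C)O2 | intermediate
19 | 4-[(1R,2S,3S,4S)-3-(3-hydroxypropyl)-1,3-dimethyl-7-oxabicyclo[2.2.1]heptan-2-yl]butan-2-one | CC(=O)CC[C@H]1[C@](C)(CCCO)[C@@H]2CC[C@@]1(C)O2 | intermediate
20 | 4-[(1R,2S,3S,4S)-1,3-dimethyl-3-(3-oxopropyl)-7-oxabicyclo[2.2.1]heptan-2-yl]butan-2-one | CC(=O)CC[C@H]1[C@](C)(CCC=O)[C@@H]2CC[C@@]1(C)O2 | intermediate
21 | 4-[(1R,2S,3S,4S)-1,3-dimethyl-3-(4-methylpent-3-en-1-yl)-7-oxabicyclo[2.2.1]heptan-2-yl]butan-2-one | CC(=O)CC[C@H]1[C@](C)(CCC=C(C)C)[C@@H]2CC[C@@]1(C)O2 | intermediate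
22 | ethyl (2E)-5-[(1R,2S,3S,4S)-1,3-dimethyl-3-(4-methylpent-3-en-1-yl)-7-oxabicyclo[2.2.1]heptan-2-yl]-3-methylpent-2-enoate | CCOC(=O)/C=C(\C)CC[C@H]1[C@](C)(CCC=C(C)C)[C@@H]2CC[C@@]1(C)O2 | intermediate
23 | (2E)-5-[(1R,2S,3S,4S)-1,3-dimethyl-3-(4-methylpent-3-en-1-yl)-7-oxabicyclo[2.2.1]heptan-2-yl]-3-methylpent-2-en-1-ol | OC/C=C(\C)CC[C@H]1[C@](C)(CCC=C(C)C)[C@@H]2CC[C@@]1(C)O2 | intermediate
24 | [(2S,3S)-3-{2-[(1R,2S,3S,4S)-1,3-dimethyl-3-(4-methylpent-3-en-1-yl)-7-oxabicyclo[2.2.1]heptan-2-yl]ethyl}-3-methyloxiran-2-yl]methanol | OC[C@@H]1O[C@@]1(C)CC[C@H]2[C@](C)(CCC=C(C)C)[C@@H]3CC[C@@]2(C)O3 | intermediate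
25 | (2R,3S)-3-{2-[(1R,2S,3S,4S)-1,3-dimethyl-3-(4-methylpent-3-en-1-yl)-7-oxabicyclo[2.2.1]heptan-2-yl]ethyl}-2-(iodomethyl)-3-methyloxirane | IC[C@@H]1O[C@@]1(C)CC[C@H]2[C@](C)(CCC=C(C)C)[C@@H]3CC[C@@]2(C)O3 | intermediate
26 | (3S)-5-[(1R,2S,3S,4S)-1,3-dimethyl-3-(4-methylpent-3-en-1-yl)-7-oxabicyclo[2.2.1]heptan-2-yl]-3-methylpent-1-en-3-ol | C=C[C@@](C)(O)CC[C@H]1[C@](C)(CCC=C(C)C)[C@@H]2CC[C@@]1(C)O2 | intermediate
27 | (3S)-5-[(1R,2S,3S,4S)-3-[(3S)-3-bromo-4-chloro-4-methylpentyl]-1,3-dimethyl-7-oxabicyclo[2.2.1]heptan-2-yl]-3-methylpent-1-en-3-ol | C=C[C@@](C)(O)CC[C@H]1[C@](C)(CC[C@H](Br)C(C)(C)Cl)[C@@H]2CC[C@@]1(C)O2 | target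

## Step count and least certain steps

Total step count: 18. Longest linear sequence: 18 steps (1 to 27); 3 and 13 enter as purchased reactants.

Step 18 (bromochlorination). Most likely to go wrong: poor facial discrimination at C14, because an achiral bromine–chlorine species formed from the two reagents can add to the olefin without the catalyst, and because the olefin has no group by which the catalyst can hold it. Acid-promoted ionisation of the allylic alcohol by traces of HCl is a second risk. Fallback (known chemistry): setting out from 26, tetrabutylammonium dichlorobromate (Bu4N+ BrCl2−) in CH2Cl2 at −20 °C should add bromine and chlorine to C14=C15 with the same Markovnikov, anti course but no facial preference. This should give 27 together with its C14 epimer (3S)-5-[(1R,2S,3S,4S)-3-[(3R)-3-bromo-4-chloro-4-methylpentyl]-1,3-dimethyl-7-oxabicyclo[2.2.1]heptan-2-yl]-3-methylpent-1-en-3-ol F1. The two are separated by preparative HPLC, and F1 is returned to 26 with zinc dust and acetic acid in methanol (reductive elimination of the vicinal dihalide) for another pass. The fallback comes back to the route at 27.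

Step 9 (key step). Most likely to go wrong: diversion of the cation manifold. The ketone oxygen may capture the C7 cation reversibly as a cyclic enol ether and slow the closure. An isomeric C6 cation may be trapped by the benzyl ether oxygen with loss of the benzyl group, or may trigger a 1,2-shift from quaternary C11 followed by pinacol-type collapse at C10. Equilibration at C6 may also be incomplete. Fallback: setting out from 16 (isolated after the methanolysis of step 8, before acid is added), intramolecular alkoxymercuration with Hg(OCOCF3)2 in CH2Cl2 over NaHCO3 at 0 °C, then aqueous NaCl, should give by anti addition chloro[(1R,2R,3R,4S)-3-[3-(benzyloxy)propyl]-1,3-dimethyl-2-[2-(2-methyl-1,3-dioxolan-2-yl)ethyl]-7-oxabicyclo[2.2.1]heptan-2-yl]mercury F2, with mercury endo on C6. Reduction with sodium amalgam, Na(Hg), in aqueous NaOH–THF replaces mercury by hydrogen with retention (unlike the radical course with NaBH4) and should give 2-{2-[(1R,2S,3S,4S)-3-[3-(benzyloxy)propyl]-1,3-dimethyl-7-oxabicyclo[2.2.1]heptan-2-yl]ethyl}-2-methyl-1,3-dioxolane F3. Aqueous HCl in acetone then frees the ketone, and the fallback comes back to the route at 18.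

Step 3 (hydroboration). Most likely to go wrong: loss of chemoselectivity, through reduction of the enone carbonyl by the dialkylborane or partial hydroboration of the isopropenyl group, and epoxidation of the enone during the oxidative work-up. Fallback: setting out from 2, the lithium enolate (LiN(i-Pr)2, THF, −78 °C) is alkylated directly with 1-(benzyloxy)-3-iodopropane in THF–DMPU, the electrophile again entering anti to the isopropenyl group. This replaces steps 2 to 4, makes no new compound and comes back to the route at 7.

Step 7 (Negishi coupling). Most likely to go wrong: slow oxidative addition and transmetallation at the crowded tetrasubstituted triflate, so that cleavage of the triflate to the ketone and protonation of the organozinc compete. Fallback: setting out from 12, a B-alkyl Suzuki–Miyaura coupling. Hydroboration of 2-methyl-2-vinyl-1,3-dioxolane with 9-BBN-H in THF gives 9-[2-(2-methyl-1,3-dioxolan-2-yl)ethyl]-9-borabicyclo[3.3.1]nonane F4, which is coupled with 12 using PdCl2(dppf) and aqueous K3PO4 in DMF at 50 °C. It comes back to the route at 15.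

Step 13 (olefination). Most likely to go wrong: incomplete E selectivity in the olefination of a methyl ketone whose two substituents differ little in size, with difficult separation of the Z ester, which would end as the C3 epimer. Fallback: setting out from 21, kinetic enolisation on the methyl side (LiN(i-Pr)2, THF, −78 °C) and trapping with ClP(O)(OEt)2 gives diethyl 4-[(1R,2S,3S,4S)-1,3-dimethyl-3-(4-methylpent-3-en-1-yl)-7-oxabicyclo[2.2.1]heptan-2-yl]but-1-en-2-yl phosphate F5. Elimination with excess LiN(i-Pr)2 gives the terminal alkyne (1R,2S,3S,4S)-2-(but-3-yn-1-yl)-1,3-dimethyl-3-(4-methylpent-3-en-1-yl)-7-oxabicyclo[2.2.1]heptane F6. Zirconium-catalysed methylalumination (AlMe3, Cp2ZrCl2 cat., CH2Cl2) followed by paraformaldehyde then delivers the E allylic alcohol by syn carbometallation. It comes back to the route at 23.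

## Further compounds

F1 | step 18 | (3S)-5-[(1R,2S,3S,4S)-3-[(3R)-3-bromo-4-chloro-4-methylpentyl]-1,3-dimethyl-7-oxabicyclo[2.2.1]heptan-2-yl]-3-methylpent-1-en-3-ol | C=C[C@@](C)(O)CC[C@H]1[C@](C)(CC[C@@H](Br)C(C)(C)Cl)[C@@H]2CC[C@@]1(C)O2
F2 | step 9 | chloro[(1R,2R,3R,4S)-3-[3-(benzyloxy)propyl]-1,3-dimethyl-2-[2-(2-methyl-1,3-dioxolan-2-yl)ethyl]-7-oxabicyclo[2.2.1]heptan-2-yl]mercury | CC1(CC[C@@]2([Hg]Cl)[C@](C)(CCCOCc3ccccc3)[C@@H]4CC[C@@]2(C)O4)OCCO1
F3 | step 9 | 2-{2-[(1R,2S,3S,4S)-3-[3-(benzyloxy)propyl]-1,3-dimethyl-7-oxabicyclo[2.2.1]heptan-2-yl]ethyl}-2-methyl-1,3-dioxolane | CC1(CC[C@H]2[C@](C)(CCCOCc3ccccc3)[C@@H]4CC[C@@]2(C)O4)OCCO1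
F0 | step 3 | none | none
F4 | step 7 | 9-[2-(2-methyl-1,3-dioxolan-2-yl)ethyl]-9-borabicyclo[3.3.1]nonane | CC1(CCB2C3CCCC2CCC3)OCCO1
F5 | step 13 | diethyl 4-[(1R,2S,3S,4S)-1,3-dimethyl-3-(4-methylpent-3-en-1-yl)-7-oxabicyclo[2.2.1]heptan-2-yl]but-1-en-2-yl phosphate | C=C(OP(=O)(OCC)OCC)CC[C@H]1[C@](C)(CCC=C(C)C)[C@@H]2CC[C@@]1(C)O2
F6 | step 13 | (1R,2S,3S,4S)-2-(but-3-yn-1-yl)-1,3-dimethyl-3-(4-methylpent-3-en-1-yl)-7-oxabicyclo[2.2.1]heptane | C#CCC[C@H]1[C@](C)(CCC=C(C)C)[C@@H]2CC[C@@]1(C)O2
A1 | alternative 1 | (4R,5S,6S)-4-(methoxymethoxy)-4,6-dimethyl-5-[2-(2-methyl-1,3-dioxolan-2-yl)ethyl]cyclohex-2-en-1-one | CC1(CC[C@H]2[C@H](C)C(=O)C=C[C@@]2(C)OCOC)OCCO1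
A2 | alternative 1 | 4-(methoxymethoxy)-4-methylcyclohexa-2,5-dien-1-one | COCOC1(C)C=CC(=O)C=C1
A3 | alternative 1 | bis[2-(2-methyl-1,3-dioxolan-2-yl)ethyl]zinc | CC1(CC[Zn]CCC2(C)OCCO2)OCCO1
A4 | alternative 2 | methyl (1S,2R,6R,7R)-7-methyl-3-oxo-4,10-dioxatricyclo[5.2.1.0^2,6]decane-2-carboxylate | O=C1OC[C@H]2[C@]1(C(=O)OC)[C@@H]1CC[C@@]2(C)O1
A5 | alternative 2 | methyl (1R,5R,6S)-6-methyl-2-oxo-6-(3-oxopropyl)-3-oxabicyclo[3.1.0]hexane-1-carboxylate | O=C1OC[C@H]2[C@]1(C(=O)OC)[C@@]2(C)CCC=O
A6 | alternative 3 | (1R,2S,3S,4S)-2-ethenyl-1,3-dimethyl-3-(4-methylpent-3-en-1-yl)-7-oxabicyclo[2.2.1]heptane | C=C[C@H]1[C@](C)(CCC=C(C)C)[C@@H]2CC[C@@]1(C)O2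
A7 | alternative 3 | (5S,6S,7E)-5-hydroxy-6-methyl-6-(4-methylpent-3-en-1-yl)-9-(trimethylsilyl)non-7-en-2-one | CC(=O)CC[C@H](O)[C@@](C)(CCC=C(C)C)/C=C/C[Si](C)(C)C
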